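The flavanone is opened at O1–C2 to a 2'-hydroxychalcone, and the chalcone is cut at C8a–O and C4a–C4. The key step exploits the fact that in ring A the ring oxygen O1 (on C8a) and the acyl carbon C4 (on C4a) sit on adjacent carbons, with the C5 methoxy group next to C4a: an aryne across C4a–C8a inserts into the C–O bond of a cinnamate and forms both bonds in one operation, without closing a ring. Its precursor is the ring A ortho-trimethylsilyl aryl triflate that already carries the complete, stereodefined side chain on C8; silicon is installed before the chain, the triflate only after the chain is complete.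

Key step: step 17

Assumption: [Rh(cod)Cl]2/(R)-BINAP and the quinidine-derived thiourea are taken to show their usual facial sense on these substrates; if either proved reversed, the antipodal ligand or the quinine-derived pseudoenantiomer would be used under otherwise unchanged conditions.
Remark: chain carbons carry diarylheptanoid numbers (C1 and C2 the CH2CH2 arm, C3 the carbinol, C5 the carbon on ring A, C6=C7 the styrene) and ring A carbons carry flavanone numbers; ketones 18 to 20 are drawn open-chain, and any cyclic hemiketal with the neighbouring phenol is expected to react through the open form.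

Step 1
Reactants: 1 5-methoxyresorcinol
Product: 2 1-methoxy-3,5-bis(methoxymethoxy)benzene
Conditions: NaH, MOMCl, DMF, 0 °C to rt
Reagents that add atoms: chloromethyl methyl ether, COCCl
Why: Double Williamson-type O-alkylation of the sodium phenoxides gives the bis-acetal, whose two OMOM groups are base-stable directors for the metalation that follows.

Step 2
Reactants: 2 1-methoxy-3,5-bis(methoxymethoxy)benzene
Product: 5 4-methoxy-2,6-bis(methoxymethoxy)benzaldehyde, via aryllithium 3 (not isolated), via lithium hemiaminal alkoxide 4 (not isolated)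
Conditions: n-BuLi, TMEDA, THF, 0 °C; DMF; aq NH4Cl
Reagents that add atoms: N,N-dimethylformamide, CN(C)C=O
Why: Directed ortho-metalation takes place at the carbon flanked by both OMOM groups (the future C8), and formylation with DMF gives the symmetrical aldehyde after collapse of the hemiaminal alkoxide on work-up.

Step 3
Reactants: 5 4-methoxy-2,6-bis(methoxymethoxy)benzaldehyde
Product: 9 4-methoxy-2,6-bis(methoxymethoxy)-3-(trimethylsilyl)benzaldehyde, via lithium amino alkoxide 6 (not isolated), via ring-lithiated amino alkoxide 7 (not isolated), via C-silylated amino alkoxide 8 (not isolated)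
Conditions: LiN(Me)CH2CH2NMe2 (from the amine and n-BuLi), THF, −20 °C; n-BuLi, −20 °C; Me3SiCl, −78 °C to rt; aq NH4Cl
Reagents that add atoms: chlorotrimethylsilane, C[Si](C)(C)Cl
Why: The formyl group is masked in the flask as an α-amino alkoxide, so a second directed ortho-metalation can occur between OMOM and OMe (the two such positions are equivalent by symmetry) and silylation there places Me3Si on the future C4a before any stereocentre exists.

Step 4
Reactants: 9 4-methoxy-2,6-bis(methoxymethoxy)-3-(trimethylsilyl)benzaldehyde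
Product: 11 2,6-dihydroxy-4-methoxy-3-(trimethylsilyl)benzaldehyde, via bis(trimethylsilyl) ether 10 (not isolated)
Conditions: Me3SiBr, 2-methyl-2-butene, CH2Cl2, −30 to 0 °C; aq NaHCO3
Reagents that add atoms: none
Why: Bromotrimethylsilane exchanges both aryl MOM acetals for silyl ethers under aprotic conditions (hydrolysed on mild basic work-up), which avoids the protic acid that would protodesilylate this electron-rich arylsilane, and both acetals are removed because a mono-cleavage could not be relied on to pick the right one.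

Step 5
Reactants: 11 2,6-dihydroxy-4-methoxy-3-(trimethylsilyl)benzaldehyde
Product: 12 2-hydroxy-4-methoxy-6-(methoxymethoxy)-3-(trimethylsilyl)benzaldehyde
Conditions: MOMCl (1.05 equiv), K2CO3, acetone, 0 °C to rt
Reagents that add atoms: chloromethyl methyl ether, COCCl
Why: Selective mono-O-alkylation, because the hydroxyl beside Me3Si is shielded and held in the hydrogen bond to the formyl oxygen, so the other hydroxyl (future C7–O) should be alkylated and the future C8a–OH stays free.

Step 6
Reactants: 12 2-hydroxy-4-methoxy-6-(methoxymethoxy)-3-(trimethylsilyl)benzaldehyde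
Product: 13 (E)-4-[2-hydroxy-4-methoxy-6-(methoxymethoxy)-3-(trimethylsilyl)phenyl]but-3-en-2-one
Conditions: Ph3P=CHC(O)CH3, toluene, 90 °C
Reagents that add atoms: 1-(triphenylphosphoranylidene)propan-2-one, CC(=O)C=P(c1ccccc1)(c1ccccc1)c1ccccc1
Why: Wittig olefination with the stabilised acetonyl ylide gives the (E)-enone and tolerates the hindered, hydrogen-bonded phenol.

Step 7
Reactants: 14 4-hydroxybenzaldehyde
Product: 15 4-(methoxymethoxy)benzaldehyde
Conditions: NaH, MOMCl, DMF, 0 °C to rt
Reagents that add atoms: chloromethyl methyl ether, COCCl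
Why: O-Alkylation of the sodium phenoxide gives the MOM ether that serves as the common source of all three 4-oxygenated aryl groups.

Step 8
Reactants: 15 4-(methoxymethoxy)benzaldehyde
Product: 17 2-{(E)-2-[4-(methoxymethoxy)phenyl]ethenyl}-4,4,5,5-tetramethyl-1,3,2-dioxaborolane, via lithium alkoxide adduct 16 (not isolated)
Conditions: CH2(Bpin)2, lithium 2,2,6,6-tetramethylpiperidide (LiTMP), THF, 0 °C; then 15, −78 °C to rt
Reagents that add atoms: bis(4,4,5,5-tetramethyl-1,3,2-dioxaborolan-2-yl)methane, CC1(C)OB(CB2OC(C)(C)C(C)(C)O2)OC1(C)C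
Why: Boron-Wittig olefination, in which the lithiated geminal bis(boronate) adds to the aldehyde and syn elimination of the boron–oxygen pair from adduct 16 gives the trans alkenylboronate.

Step 9
Reactants: 13 (E)-enone; 17 (E)-alkenylboronate
Product: 18 (4S,5E)-4-[2-hydroxy-4-methoxy-6-(methoxymethoxy)-3-(trimethylsilyl)phenyl]-6-[4-(methoxymethoxy)phenyl]hex-5-en-2-one
Conditions: [Rh(cod)Cl]2 (3 mol%), (R)-BINAP (7 mol%), aq KOH, 1,4-dioxane/H2O 10:1, 60 °C
Reagents that add atoms: none
Why: Hayashi–Miyaura rhodium-catalysed 1,4-addition of the alkenylboronate to the (E)-methyl enone, in which the (R)-BINAP complex differentiates the enone faces so that the chain C5 stereocentre (C4 of the hexenone) is set as S by catalyst control.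

Step 10
Reactants: 18 methyl ketone; 15 4-(methoxymethoxy)benzaldehyde
Product: 20 (1E,5S,6E)-5-[2-hydroxy-4-methoxy-6-(methoxymethoxy)-3-(trimethylsilyl)phenyl]-1,7-bis[4-(methoxymethoxy)phenyl]hepta-1,6-dien-3-one, via aldol adduct 19 (not isolated)
Conditions: NaOH, EtOH/H2O, rt
Reagents that add atoms: none
Why: Claisen–Schmidt condensation at the methyl group (the C4 methylene is shielded by the C5 branch) installs C1 with its aryl group and turns the ketone into a styryl ketone, the substrate class on which an asymmetric carbonyl reduction is reliable.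

Step 11
Reactants: 20 dienone
Product: 21 (1E,3R,5S,6E)-5-[2-hydroxy-4-methoxy-6-(methoxymethoxy)-3-(trimethylsilyl)phenyl]-1,7-bis[4-(methoxymethoxy)phenyl]hepta-1,6-dien-3-ol
Conditions: (S)-2-methyl-CBS-oxazaborolidine (20 mol%), catecholborane, toluene, −78 °C
Reagents that add atoms: none
Why: Corey–Bakshi–Shibata reduction, in which the styryl group acts as the large substituent and the C4 methylene arm as the small one, so the (S)-catalyst should set C3 as R (the geometry that is named 3S once C1=C2 is saturated), and any C3 epimer is a separable diastereomer.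

Step 12
Reactants: 21 allylic alcohol
Product: 22 (3S,5S,6E)-5-[2-hydroxy-4-methoxy-6-(methoxymethoxy)-3-(trimethylsilyl)phenyl]-1,7-bis[4-(methoxymethoxy)phenyl]hept-6-en-3-ol
Conditions: LiAlH4, THF, 0 °C to reflux; aq potassium sodium tartrate
Reagents that add atoms: none
Why: Alkoxide-directed hydroalumination of a cinnamyl-type alcohol, in which the aluminium alkoxide on C3 delivers hydride to C2 within a five-membered ring, so only the C1=C2 bond is saturated while the C6=C7 styrene (no neighbouring alkoxide), the aryl–silicon bond and both stereocentres are left alone.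

Step 13
Reactants: 22 phenol diol
Product: 23 6-[(3S,5S,6E)-3-hydroxy-1,7-bis[4-(methoxymethoxy)phenyl]hept-6-en-5-yl]-3-methoxy-5-(methoxymethoxy)-2-(trimethylsilyl)phenyl trifluoromethanesulfonate
Conditions: PhNTf2, DBU, MeCN, rt to 40 °C
Reagents that add atoms: N-phenylbis(trifluoromethanesulfonimide), O=S(=O)(N(c1ccccc1)S(=O)(=O)C(F)(F)F)C(F)(F)F
Why: Phenol-selective triflation, since only the phenoxide formed with DBU reacts with PhNTf2 and the secondary alcohol does not, so the ortho-silylaryl triflate is completed without organolithium or fluoride once the stereocentres are in place.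

Step 14
Reactants: 23 silyl triflate alcohol
Product: 24 3-methoxy-5-(methoxymethoxy)-6-[(3S,5S,6E)-3-(methoxymethoxy)-1,7-bis[4-(methoxymethoxy)phenyl]hept-6-en-5-yl]-2-(trimethylsilyl)phenyl trifluoromethanesulfonate
Conditions: MOMCl, i-Pr2NEt, Bu4NI (cat.), CH2Cl2, 0 °C to rt
Reagents that add atoms: chloromethyl methyl ether, COCCl
Why: Acetal formation with a hindered amine base masks the C3 hydroxyl, which would otherwise add to the aryne at C8a through a six-membered ring, and the silyl triflate survives because no fluoride or strong nucleophile is present.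

Step 15
Reactants: 15 4-(methoxymethoxy)benzaldehyde
Product: 26 (E)-3-[4-(methoxymethoxy)phenyl]prop-2-enoic acid, via arylidenemalonic acid 25 (not isolated)
Conditions: malonic acid, pyridine, piperidine (cat.), 90 °C
Reagents that add atoms: malonic acid, OC(=O)CC(O)=O
Why: Knoevenagel–Doebner condensation with decarboxylation of the arylidenemalonic acid gives the (E)-cinnamic acid under basic conditions that keep the MOM ether intact.

Step 16
Reactants: 26 (E)-3-[4-(methoxymethoxy)phenyl]prop-2-enoic acid
Product: 27 cesium (E)-3-[4-(methoxymethoxy)phenyl]prop-2-enoate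
Conditions: CsOH·H2O (1.0 equiv), MeOH, rt; evaporation, azeotropic drying with toluene, vacuum
Reagents that add atoms: cesium hydroxide, [Cs+].[OH-]
Why: Neutralisation with one equivalent of base gives the anhydrous cesium carboxylate, so that the aryne insertion can be run without any proton source.

Step 17
Reactants: 24 ortho-silylaryl triflate; 27 cesium cinnamate
Product: 30 (E)-1-{2-hydroxy-6-methoxy-4-(methoxymethoxy)-3-[(3S,5S,6E)-3-(methoxymethoxy)-1,7-bis[4-(methoxymethoxy)phenyl]hept-6-en-5-yl]phenyl}-3-[4-(methoxymethoxy)phenyl]prop-2-en-1-one, via aryne 28 (not isolated), via cesium phenoxide 29 (not isolated)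
Conditions: 27 (2.5 equiv), CsF, 18-crown-6, THF, rt to 45 °C, slow addition of 24; pH 7 phosphate buffer, 0 °C
Reagents that add atoms: none
Why: Fluoride attacks silicon and expels triflate to give aryne 28 across C4a–C8a; the carboxylate oxygen of 27 adds to C8a, and the C4a aryl anion so formed attacks the neighbouring ester carbonyl through a four-membered alkoxide whose opening makes the C4a–C4 bond and releases the C8a phenoxide 29. The closest known reaction type is the fluoride-induced insertion of arynes from ortho-silylaryl triflates into the C–O bond of carboxylic acids, which gives ortho-hydroxyaryl ketones. No ring is closed and no stereocentre is formed, and the C3 and C5 stereocentres are not touched by the mild, non-acidic conditions. The step needs regioselectivity (oxygen on C8a, acyl on C4a), and the C5 methoxy group secures it by polarising the aryne so that the nucleophile enters at the distal carbon and the negative charge builds up at C4a next to the C5–O bond, an effect that has to outweigh the shielding of C8a by the C8 chain. It also needs the chalcone to stay open: the preformed cesium salt brings no proton, so the aryl anion is not quenched before acyl transfer and the product rests as phenoxide 29, whose conjugate addition to the enone is reversible and unfavourable until the cold neutral quench. Slow addition of 24 to an excess of 27 keeps the carboxylate ahead of the product phenoxide and of the acetal oxygens as traps for the aryne.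

Step 18
Reactants: 30 2'-hydroxychalcone
Product: 31 (2S)-5-methoxy-7-(methoxymethoxy)-8-[(3S,5S,6E)-3-(methoxymethoxy)-1,7-bis[4-(methoxymethoxy)phenyl]hept-6-en-5-yl]-2-[4-(methoxymethoxy)phenyl]-2,3-dihydro-4H-chromen-4-one
Conditions: N-[3,5-bis(trifluoromethyl)phenyl]-N'-(9-deoxy-epi-quinidin-9-yl)thiourea (20 mol%), toluene, rt
Reagents that add atoms: none
Why: Intramolecular oxa-Michael addition (6-endo-trig closure of O1–C2) under bifunctional catalysis, the quinuclidine nitrogen activating the phenol and the thiourea the enone carbonyl, so that C2 is set as S by catalyst control, and because the chain is already stereodefined the C2 epimer is a diastereomer that can be separated.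

Step 19
Reactants: 31 penta-MOM flavanone
Product: 32 (2S)-7-hydroxy-8-[(3S,5S,6E)-3-hydroxy-1,7-bis(4-hydroxyphenyl)hept-6-en-5-yl]-2-(4-hydroxyphenyl)-5-methoxy-2,3-dihydro-4H-chromen-4-one
Conditions: ZnBr2, n-PrSH, CH2Cl2, 0 °C; pH 7 buffer
Reagents that add atoms: none
Why: Lewis acid-assisted acetal exchange, in which ZnBr2 activates each MOM acetal and the thiol takes up the methoxymethyl group, should cleave the four aryl and the one alkyl MOM ether quickly at 0 °C without protic acid or base, which protects the C2 stereocentre and the 4-hydroxystyrene.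

Compound list
1 | 5-methoxyresorcinol (5-methoxybenzene-1,3-diol) | COc1cc(O)cc(O)c1 | starting material
2 | 1-methoxy-3,5-bis(methoxymethoxy)benzene | COc1cc(OCOC)cc(OCOC)c1 | intermediate
3 | [4-methoxy-2,6-bis(methoxymethoxy)phenyl]lithium | COc1cc(OCOC)c([Li])c(OCOC)c1 | intermediate
4 | lithium (dimethylamino)[4-methoxy-2,6-bis(methoxymethoxy)phenyl]methanolate (racemic) | COc1cc(OCOC)c(C([O-])N(C)C)c(OCOC)c1.[Li+] | intermediate
5 | 4-methoxy-2,6-bis(methoxymethoxy)benzaldehyde | COc1cc(OCOC)c(C=O)c(OCOC)c1 | intermediate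
6 | lithium {[2-(dimethylamino)ethyl](methyl)amino}[4-methoxy-2,6-bis(methoxymethoxy)phenyl]methanolate (racemic) | COc1cc(OCOC)c(C([O-])N(C)CCN(C)C)c(OCOC)c1.[Li+] | intermediate
7 | 3-lithio derivative of 6 (racemic) | COc1cc(OCOC)c(C([O-])N(C)CCN(C)C)c(OCOC)c1[Li].[Li+] | intermediate
8 | 3-(trimethylsilyl) derivative of 6 (racemic) | COc1cc(OCOC)c(C([O-])N(C)CCN(C)C)c(OCOC)c1[Si](C)(C)C.[Li+] | intermediate
9 | 4-methoxy-2,6-bis(methoxymethoxy)-3-(trimethylsilyl)benzaldehyde | COc1cc(OCOC)c(C=O)c(OCOC)c1[Si](C)(C)C | intermediate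
10 | 4-methoxy-3-(trimethylsilyl)-2,6-bis(trimethylsilyloxy)benzaldehyde | COc1cc(O[Si](C)(C)C)c(C=O)c(O[Si](C)(C)C)c1[Si](C)(C)C | intermediate
11 | 2,6-dihydroxy-4-methoxy-3-(trimethylsilyl)benzaldehyde | COc1cc(O)c(C=O)c(O)c1[Si](C)(C)C | intermediate
12 | 2-hydroxy-4-methoxy-6-(methoxymethoxy)-3-(trimethylsilyl)benzaldehyde | COc1cc(OCOC)c(C=O)c(O)c1[Si](C)(C)C | intermediate
13 | (E)-4-[2-hydroxy-4-methoxy-6-(methoxymethoxy)-3-(trimethylsilyl)phenyl]but-3-en-2-one | COc1cc(OCOC)c(/C=C/C(C)=O)c(O)c1[Si](C)(C)C | intermediate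
14 | 4-hydroxybenzaldehyde | O=Cc1ccc(O)cc1 | starting material
15 | 4-(methoxymethoxy)benzaldehyde | COCOc1ccc(C=O)cc1 | intermediate
16 | lithium 1-[4-(methoxymethoxy)phenyl]-2,2-bis(4,4,5,5-tetramethyl-1,3,2-dioxaborolan-2-yl)ethanolate (racemic) | COCOc1ccc(C([O-])C(B2OC(C)(C)C(C)(C)O2)B2OC(C)(C)C(C)(C)O2)cc1.[Li+] | intermediate
17 | 2-{(E)-2-[4-(methoxymethoxy)phenyl]ethenyl}-4,4,5,5-tetramethyl-1,3,2-dioxaborolane | COCOc1ccc(/C=C/B2OC(C)(C)C(C)(C)O2)cc1 | intermediate
18 | (4S,5E)-4-[2-hydroxy-4-methoxy-6-(methoxymethoxy)-3-(trimethylsilyl)phenyl]-6-[4-(methoxymethoxy)phenyl]hex-5-en-2-one | COc1cc(OCOC)c([C@H](/C=C/c2ccc(OCOC)cc2)CC(C)=O)c(O)c1[Si](C)(C)C | intermediate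
19 | (5S,6E)-1-hydroxy-5-[2-hydroxy-4-methoxy-6-(methoxymethoxy)-3-(trimethylsilyl)phenyl]-1,7-bis[4-(methoxymethoxy)phenyl]hept-6-en-3-one (both C1 epimers) | COc1cc(OCOC)c([C@H](/C=C/c2ccc(OCOC)cc2)CC(=O)CC(O)c2ccc(OCOC)cc2)c(O)c1[Si](C)(C)C | intermediate
20 | (1E,5S,6E)-5-[2-hydroxy-4-methoxy-6-(methoxymethoxy)-3-(trimethylsilyl)phenyl]-1,7-bis[4-(methoxymethoxy)phenyl]hepta-1,6-dien-3-one | COc1cc(OCOC)c([C@H](/C=C/c2ccc(OCOC)cc2)CC(=O)/C=C/c2ccc(OCOC)cc2)c(O)c1[Si](C)(C)C | intermediate
21 | (1E,3R,5S,6E)-5-[2-hydroxy-4-methoxy-6-(methoxymethoxy)-3-(trimethylsilyl)phenyl]-1,7-bis[4-(methoxymethoxy)phenyl]hepta-1,6-dien-3-ol | COc1cc(OCOC)c([C@H](/C=C/c2ccc(OCOC)cc2)C[C@@H](O)/C=C/c2ccc(OCOC)cc2)c(O)c1[Si](C)(C)C | intermediate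
22 | (3S,5S,6E)-5-[2-hydroxy-4-methoxy-6-(methoxymethoxy)-3-(trimethylsilyl)phenyl]-1,7-bis[4-(methoxymethoxy)phenyl]hept-6-en-3-ol | COc1cc(OCOC)c([C@H](/C=C/c2ccc(OCOC)cc2)C[C@@H](O)CCc2ccc(OCOC)cc2)c(O)c1[Si](C)(C)C | intermediate
23 | 6-[(3S,5S,6E)-3-hydroxy-1,7-bis[4-(methoxymethoxy)phenyl]hept-6-en-5-yl]-3-methoxy-5-(methoxymethoxy)-2-(trimethylsilyl)phenyl trifluoromethanesulfonate | COc1cc(OCOC)c([C@H](/C=C/c2ccc(OCOC)cc2)C[C@@H](O)CCc2ccc(OCOC)cc2)c(OS(=O)(=O)C(F)(F)F)c1[Si](C)(C)C | intermediate
24 | 3-methoxy-5-(methoxymethoxy)-6-[(3S,5S,6E)-3-(methoxymethoxy)-1,7-bis[4-(methoxymethoxy)phenyl]hept-6-en-5-yl]-2-(trimethylsilyl)phenyl trifluoromethanesulfonate | COc1cc(OCOC)c([C@H](/C=C/c2ccc(OCOC)cc2)C[C@@H](OCOC)CCc2ccc(OCOC)cc2)c(OS(=O)(=O)C(F)(F)F)c1[Si](C)(C)C | intermediate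
25 | 2-[4-(methoxymethoxy)benzylidene]propanedioic acid | OC(=O)C(=Cc1ccc(OCOC)cc1)C(O)=O | intermediate
26 | (E)-3-[4-(methoxymethoxy)phenyl]prop-2-enoic acid | OC(=O)/C=C/c1ccc(OCOC)cc1 | intermediate
27 | cesium (E)-3-[4-(methoxymethoxy)phenyl]prop-2-enoate | [Cs+].[O-]C(=O)/C=C/c1ccc(OCOC)cc1 | intermediate
28 | 3-methoxy-5-(methoxymethoxy)-6-[(3S,5S,6E)-3-(methoxymethoxy)-1,7-bis[4-(methoxymethoxy)phenyl]hept-6-en-5-yl]-1,2-didehydrobenzene (aryne across C4a–C8a) | COC1=CC(OCOC)=C([C@H](/C=C/c2ccc(OCOC)cc2)C[C@@H](OCOC)CCc2ccc(OCOC)cc2)C#C1 | intermediate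
29 | cesium 3-methoxy-5-(methoxymethoxy)-6-[(3S,5S,6E)-3-(methoxymethoxy)-1,7-bis[4-(methoxymethoxy)phenyl]hept-6-en-5-yl]-2-{(E)-3-[4-(methoxymethoxy)phenyl]prop-2-enoyl}phenolate | COc1cc(OCOC)c([C@H](/C=C/c2ccc(OCOC)cc2)C[C@@H](OCOC)CCc2ccc(OCOC)cc2)c([O-])c1C(=O)/C=C/c1ccc(OCOC)cc1.[Cs+] | intermediate
30 | (E)-1-{2-hydroxy-6-methoxy-4-(methoxymethoxy)-3-[(3S,5S,6E)-3-(methoxymethoxy)-1,7-bis[4-(methoxymethoxy)phenyl]hept-6-en-5-yl]phenyl}-3-[4-(methoxymethoxy)phenyl]prop-2-en-1-one | COc1cc(OCOC)c([C@H](/C=C/c2ccc(OCOC)cc2)C[C@@H](OCOC)CCc2ccc(OCOC)cc2)c(O)c1C(=O)/C=C/c1ccc(OCOC)cc1 | intermediate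
31 | (2S)-5-methoxy-7-(methoxymethoxy)-8-[(3S,5S,6E)-3-(methoxymethoxy)-1,7-bis[4-(methoxymethoxy)phenyl]hept-6-en-5-yl]-2-[4-(methoxymethoxy)phenyl]-2,3-dihydro-4H-chromen-4-one | COc1cc(OCOC)c([C@H](/C=C/c2ccc(OCOC)cc2)C[C@@H](OCOC)CCc2ccc(OCOC)cc2)c2c1C(=O)C[C@@H](c1ccc(OCOC)cc1)O2 | intermediate
32 | (2S)-7-hydroxy-8-[(3S,5S,6E)-3-hydroxy-1,7-bis(4-hydroxyphenyl)hept-6-en-5-yl]-2-(4-hydroxyphenyl)-5-methoxy-2,3-dihydro-4H-chromen-4-one | COc1cc(O)c([C@H](/C=C/c2ccc(O)cc2)C[C@@H](O)CCc2ccc(O)cc2)c2c1C(=O)C[C@@H](c1ccc(O)cc1)O2 | target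

Total step count: 19. Longest linear sequence: 15 steps (steps 1 to 6, 9 to 14, 17 to 19).

Steps most likely to fail

Step 17. What may go wrong: capture of the aryne at C8a by the bulky cinnamate is slowed by the C8 chain, so that the aryne is consumed by the product phenoxide or is attacked at C4a, or the unsaturated acyl group undergoes conjugate addition or cyclisation under the basic conditions. The fallback sets out from 24 and comes back at 30. Cesium acetate, a smaller nucleophile whose ketone cannot cyclise, is inserted with CsF and 18-crown-6 in THF; this gives, by way of aryne 28 and the cesium phenoxide of the acetophenone F1, the ortho-hydroxyacetophenone F2. Claisen–Schmidt condensation of F2 with aldehyde 15 (KOH, EtOH, rt) then passes through the aldol adduct F3 and builds the enone of chalcone 30 by condensation instead of carrying it in with the acid.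

Step 9. What may go wrong: insertion of the doubly ortho-substituted β-aryl enone into the alkenyl–rhodium bond is slow, so that protodeboronation of 17 wins, or the enone faces are poorly differentiated. The fallback sets out from 13 and 17 and comes back at 18 by a metal-free, diol-catalysed conjugate alkenylboration. The pinacol ester 17 is cleaved (NaIO4, NH4OAc, acetone/H2O) to (E)-2-[4-(methoxymethoxy)phenyl]ethenylboronic acid F4. F4 is then added to enone 13 with 3,3'-bis(pentafluorophenyl)-BINOL (20 mol%, the enantiomer that gives the 4S ketone), Mg(OtBu)2 (10 mol%) and 4 Å molecular sieves in toluene at reflux, which gives 18.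

Step 12. What may go wrong: the electron-rich aryl group slows hydride delivery to C2, so that the hydroalumination stalls or needs conditions under which material is lost. The fallback sets out from 20 and comes back at 22 by reversing the order of the two reductions. Conjugate reduction of enone 20 with [(Ph3P)CuH]6 (toluene, rt) gives the saturated ketone F5. F5 is then reduced with the (R)-CBS catalyst and catecholborane; reagent control is weaker on this dialkyl ketone, but the C3 epimers are diastereomers and the 3S alcohol 22 is isolated by chromatography.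

Further compounds
F1 | step 17 | cesium 2-acetyl-3-methoxy-5-(methoxymethoxy)-6-[(3S,5S,6E)-3-(methoxymethoxy)-1,7-bis[4-(methoxymethoxy)phenyl]hept-6-en-5-yl]phenolate | COc1cc(OCOC)c([C@H](/C=C/c2ccc(OCOC)cc2)C[C@@H](OCOC)CCc2ccc(OCOC)cc2)c([O-])c1C(C)=O.[Cs+]
F2 | step 17 | 1-{2-hydroxy-6-methoxy-4-(methoxymethoxy)-3-[(3S,5S,6E)-3-(methoxymethoxy)-1,7-bis[4-(methoxymethoxy)phenyl]hept-6-en-5-yl]phenyl}ethan-1-one | COc1cc(OCOC)c([C@H](/C=C/c2ccc(OCOC)cc2)C[C@@H](OCOC)CCc2ccc(OCOC)cc2)c(O)c1C(C)=O
F3 | step 17 | 3-hydroxy-1-{2-hydroxy-6-methoxy-4-(methoxymethoxy)-3-[(3S,5S,6E)-3-(methoxymethoxy)-1,7-bis[4-(methoxymethoxy)phenyl]hept-6-en-5-yl]phenyl}-3-[4-(methoxymethoxy)phenyl]propan-1-one (both carbinol epimers) | COc1cc(OCOC)c([C@H](/C=C/c2ccc(OCOC)cc2)C[C@@H](OCOC)CCc2ccc(OCOC)cc2)c(O)c1C(=O)CC(O)c1ccc(OCOC)cc1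
F4 | step 9 | (E)-2-[4-(methoxymethoxy)phenyl]ethenylboronic acid | OB(O)/C=C/c1ccc(OCOC)cc1
F5 | step 12 | (5S,6E)-5-[2-hydroxy-4-methoxy-6-(methoxymethoxy)-3-(trimethylsilyl)phenyl]-1,7-bis[4-(methoxymethoxy)phenyl]hept-6-en-3-one | COc1cc(OCOC)c([C@H](/C=C/c2ccc(OCOC)cc2)CC(=O)CCc2ccc(OCOC)cc2)c(O)c1[Si](C)(C)C
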